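**Plan**

- Retrosynthetic cuts, in order: the seven O-benzyl groups; upper C3–O and C4–H (hydroboration of a 4-aryl-2H-chromene); the bond from upper C4 to ring B (aryl-metal addition to a (2S)-flavanone, then dehydration); lower C3–O and C2–H (hydroboration of a 4H-chromene); lower C2–C3 (ring closure); the phenol ester C–O; the allyl C–C bond on ring A (Claisen).
- Enabling feature: in the lower pyran ring (ring C), C2 carries only O1 of ring A and the tetrasubstituted catechol ring B. O1–C2 can therefore be carried as a phenyl benzoate and C4–C3 as an allyl group ortho to that oxygen on ring A; a titanium methylidene converts the ester carbonyl and the allyl terminus into the endocyclic C2=C3 bond.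
- Forward order: ring A receives its allyl group, is esterified with the brominated ring B acid, ring C is closed and hydroborated. The ring B bromide is then metalated and added to a flavanone that already holds the upper benzo ring D, pyran ring F and catechol ring E; dehydration and a second hydroboration complete ring F; hydrogenolysis ends the route.
- Stereochemistry: lower C2/C3 are trans by syn hydroboration of the ring alkene, with the absolute sense from IpcBH2. Upper C2 comes from asymmetric conjugate addition to a chromone. Upper C3 and C4 come from hydroboration anti to the C2 aryl group. Joining two enantioenriched halves allows residual stereoisomers to be removed as diastereomers.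

Key step: step 5

Remark: the sense of induction of the pinene-derived borane (step 6) and of the pyridine-oxazoline ligand (step 9) is assigned by analogy with 1-arylcycloalkenes and cyclic enones; if a pilot run shows the opposite sense, the antipodal reagent or ligand is used with no other change.

**Route**

Step 1
Reactants: 1 3,4-bis(benzyloxy)benzoic acid
Product: 2 4,5-bis(benzyloxy)-2-bromobenzoic acid
Conditions: Br2, NaOAc, AcOH, rt
Reagents that add atoms: bromine, BrBr
Why: Electrophilic aromatic bromination should occur at the open position para to the 3-benzyloxy group and ortho to the carboxyl group, the most activated site of a 3,4-dialkoxybenzoic acid, while acetate buffers HBr so that the benzyl ethers survive.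

Step 2
Reactants: 3 3-(benzyloxy)phenol
Product: 4 1-(allyloxy)-3-(benzyloxy)benzene
Conditions: allyl bromide, K2CO3, acetone, reflux
Reagents that add atoms: allyl bromide, C=CCBr
Why: Williamson ether synthesis on the phenoxide.

Step 3
Reactants: 4 1-(allyloxy)-3-(benzyloxy)benzene
Product: 5 2-allyl-5-(benzyloxy)phenol
Conditions: PhNEt2, 200 °C (sealed tube); chromatography
Reagents that add atoms: none
Why: Aromatic Claisen rearrangement ([3,3]-sigmatropic shift, then tautomerisation) is expected to favour the ortho position para to the benzyloxy group over the crowded position between the two oxygens, and the minor regioisomer is removed by chromatography.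

Step 4
Reactants: 2 4,5-bis(benzyloxy)-2-bromobenzoic acid; 5 2-allyl-5-(benzyloxy)phenol
Product: 6 2-allyl-5-(benzyloxy)phenyl 4,5-bis(benzyloxy)-2-bromobenzoate
Conditions: EDC·HCl, DMAP (cat.), CH2Cl2, 0 °C to rt
Reagents that add atoms: none
Why: Steglich-type carbodiimide esterification, in which DMAP acyl transfer should overcome the ortho-bromo hindrance and the phenol is the only nucleophile present.

Step 5
Reactants: 6 2-allyl-5-(benzyloxy)phenyl 4,5-bis(benzyloxy)-2-bromobenzoate
Product: 8 7-(benzyloxy)-2-[4,5-bis(benzyloxy)-2-bromophenyl]-4H-chromene, via acyclic enol ether 7 (not isolated)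
Conditions: Tebbe reagent Cp2Ti(μ-Cl)(μ-CH2)AlMe2 (4 equiv), pyridine (cat.), THF, 0 °C to rt, then reflux; 0.1 M NaOH quench, filtration through basic alumina
Reagents that add atoms: none
Why: Cp2Ti=CH2 released from the Tebbe reagent should first methylenate the aryl ester carbonyl through an oxatitanacyclobutane to give enol ether 7; a further equivalent then exchanges with the allyl terminus (titanacyclobutane, loss of ethylene) to a titanium alkylidene that adds across the new 1,1-disubstituted enol-ether double bond and cycloreverts, forming the C2=C3 bond. The closest known reaction type is the one-flask Tebbe conversion of olefinic esters into six- and seven-membered cyclic enol ethers (carbonyl olefination followed by ring-closing olefin metathesis). The one ring closed is the six-membered pyran ring C fused to ring A, closed by ring-closing metathesis with the new double bond endocyclic. No stereocenter is formed here; the step fixes the ring alkene from which syn hydroboration in step 6 must deliver the 2,3-trans pair. The selectivity needed is reaction at the only carbonyl group and the only two alkenes, which the substrate secures because benzyl ethers and the aryl bromide are inert to titanium alkylidenes, and retention of the 4H-chromene double-bond position, which the non-acidic medium and basic work-up protect.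

Step 6
Reactants: 8 7-(benzyloxy)-2-[4,5-bis(benzyloxy)-2-bromophenyl]-4H-chromene
Product: 10 (2R,3S)-7-(benzyloxy)-2-[4,5-bis(benzyloxy)-2-bromophenyl]chroman-3-ol, via alkyl(isopinocampheyl)borane 9 (not isolated)
Conditions: IpcBH2 [pre-formed from (+)-α-pinene], THF, −25 °C to 0 °C; then NaOH aq., H2O2, 0 °C to rt
Reagents that add atoms: hydrogen peroxide, OO
Why: Asymmetric hydroboration-oxidation should place boron at C3 (β to the ring oxygen, distal to the aryl group) and hydrogen at C2 on the same face, so that oxidation with retention gives the 2,3-trans alcohol, with the face chosen by the chiral borane by analogy with 1-arylcycloalkenes, which give the spatially corresponding trans-2-arylcycloalkanols, and with low temperature suppressing β-elimination of the β-aryloxy borane.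

Step 7
Reactants: 10 (2R,3S)-7-(benzyloxy)-2-[4,5-bis(benzyloxy)-2-bromophenyl]chroman-3-ol
Product: 11 (2R,3S)-3,7-bis(benzyloxy)-2-[4,5-bis(benzyloxy)-2-bromophenyl]chromane
Conditions: NaH, BnBr, Bu4NI (cat.), DMF, 0 °C to rt
Reagents that add atoms: benzyl bromide, BrCc1ccccc1
Why: Williamson benzylation of the secondary alkoxide protects the 3-OH against the organolithium step without touching either stereocenter.

Step 8
Reactants: 12 7-hydroxy-4H-chromen-4-one
Product: 13 7-(benzyloxy)-4H-chromen-4-one
Conditions: BnBr, K2CO3, DMF, 60 °C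
Reagents that add atoms: benzyl bromide, BrCc1ccccc1
Why: Williamson ether synthesis on the acidic 7-phenol.

Step 9
Reactants: 13 7-(benzyloxy)-4H-chromen-4-one; 14 [3,4-bis(benzyloxy)phenyl]boronic acid
Product: 15 (2S)-7-(benzyloxy)-2-[3,4-bis(benzyloxy)phenyl]chroman-4-one
Conditions: Pd(OCOCF3)2 (5 mol%), (R)-t-BuPyOX (6 mol%), NH4PF6 (30 mol%), H2O (5 equiv), ClCH2CH2Cl, 60 °C
Reagents that add atoms: none
Why: Palladium-catalysed asymmetric conjugate addition of an arylboronic acid to a chromone (aryl-palladium insertion into C2=C3, protonolysis of the palladium enolate) should set C2 under control of the chiral pyridine-oxazoline ligand, whose enantiomer is chosen to give the (2S) ketone.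

Step 10
Reactants: 11 (2R,3S)-3,7-bis(benzyloxy)-2-[4,5-bis(benzyloxy)-2-bromophenyl]chromane; 15 (2S)-7-(benzyloxy)-2-[3,4-bis(benzyloxy)phenyl]chroman-4-one
Product: 19 (2S)-7-(benzyloxy)-4-{4,5-bis(benzyloxy)-2-[(2R,3S)-3,7-bis(benzyloxy)chroman-2-yl]phenyl}-2-[3,4-bis(benzyloxy)phenyl]-2H-chromene, via aryllithium 16 (not isolated), via arylcerium dichloride 17 (not isolated), via tertiary carbinol 18 (not isolated)
Conditions: 11, n-BuLi, THF, −78 °C; CeCl3 (anhydrous), −78 °C; then 15, −78 °C to −40 °C; NH4Cl aq.; crude 18: PPTS (cat.), toluene, 40 °C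
Reagents that add atoms: none
Why: Bromine-lithium exchange, transmetalation to the weakly basic organocerium reagent, 1,2-addition to the enolisable ketone and acid-catalysed E1 dehydration of the doubly benzylic tertiary alcohol should give the 4-aryl-2H-chromene, the carbinol configuration being irrelevant because it is removed and the three existing stereocenters being untouched.

Step 11
Reactants: 19 (2S)-7-(benzyloxy)-4-{4,5-bis(benzyloxy)-2-[(2R,3S)-3,7-bis(benzyloxy)chroman-2-yl]phenyl}-2-[3,4-bis(benzyloxy)phenyl]-2H-chromene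
Product: 21 (2R,3S,4R)-7-(benzyloxy)-4-{4,5-bis(benzyloxy)-2-[(2R,3S)-3,7-bis(benzyloxy)chroman-2-yl]phenyl}-2-[3,4-bis(benzyloxy)phenyl]chroman-3-ol, via alkylborane 20 (not isolated)
Conditions: BH3·THF, THF, 0 °C to rt; then NaOH aq., H2O2, 0 °C to rt
Reagents that add atoms: hydrogen peroxide, OO
Why: Hydroboration-oxidation of the trisubstituted aryl alkene should add boron to C3 from the face opposite the C2 aryl group and hydrogen to C4 on the same face, giving the 2,3-trans-3,4-trans alcohol with both new centers relayed from upper C2.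

Step 12
Reactants: 21 (2R,3S,4R)-7-(benzyloxy)-4-{4,5-bis(benzyloxy)-2-[(2R,3S)-3,7-bis(benzyloxy)chroman-2-yl]phenyl}-2-[3,4-bis(benzyloxy)phenyl]chroman-3-ol
Product: 22 (2R,3S,4R)-2-(3,4-dihydroxyphenyl)-4-{2-[(2R,3S)-3,7-dihydroxychroman-2-yl]-4,5-dihydroxyphenyl}chroman-3,7-diol
Conditions: H2 (1 atm), Pd(OH)2/C, THF/MeOH, rt
Reagents that add atoms: none
Why: Hydrogenolysis of the seven benzyl ethers under neutral conditions at atmospheric pressure is expected to leave the flavan C2–O bonds and the diarylmethine C–C bond intact.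

**Compound list**

1 | 3,4-bis(benzyloxy)benzoic acid | OC(=O)c1ccc(OCc2ccccc2)c(OCc2ccccc2)c1 | starting material
2 | 4,5-bis(benzyloxy)-2-bromobenzoic acid | OC(=O)c1cc(OCc2ccccc2)c(OCc2ccccc2)cc1Br | intermediate
3 | 3-(benzyloxy)phenol | Oc1cccc(OCc2ccccc2)c1 | starting material
4 | 1-(allyloxy)-3-(benzyloxy)benzene | C=CCOc1cccc(OCc2ccccc2)c1 | intermediate
5 | 2-allyl-5-(benzyloxy)phenol | C=CCc1ccc(OCc2ccccc2)cc1O | intermediate
6 | 2-allyl-5-(benzyloxy)phenyl 4,5-bis(benzyloxy)-2-bromobenzoate | C=CCc1ccc(OCc2ccccc2)cc1OC(=O)c1cc(OCc2ccccc2)c(OCc2ccccc2)cc1Br | intermediate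
7 | 1-allyl-4-(benzyloxy)-2-{[1-(4,5-bis(benzyloxy)-2-bromophenyl)vinyl]oxy}benzene (acyclic enol ether) | C=CCc1ccc(OCc2ccccc2)cc1OC(=C)c1cc(OCc2ccccc2)c(OCc2ccccc2)cc1Br | intermediate (not isolated)
8 | 7-(benzyloxy)-2-[4,5-bis(benzyloxy)-2-bromophenyl]-4H-chromene | Brc1cc(OCc2ccccc2)c(OCc2ccccc2)cc1C1=CCc2ccc(OCc3ccccc3)cc2O1 | intermediate
9 | [7-(benzyloxy)-2-(4,5-bis(benzyloxy)-2-bromophenyl)chroman-3-yl](isopinocampheyl)borane, boron at C3 trans to the C2 aryl group, C2 and C3 arranged as in 10, isopinocampheyl from (+)-α-pinene | c1ccccc1COc1ccc2c(c1)O[C@H](c1cc(OCc3ccccc3)c(OCc3ccccc3)cc1Br)[C@@H](B[C@@H]1C[C@@H]3C[C@H]([C@H]1C)C3(C)C)C2 | intermediate (not isolated)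
10 | (2R,3S)-7-(benzyloxy)-2-[4,5-bis(benzyloxy)-2-bromophenyl]chroman-3-ol | c1ccccc1COc1ccc2c(c1)O[C@H](c1cc(OCc3ccccc3)c(OCc3ccccc3)cc1Br)[C@@H](O)C2 | intermediate
11 | (2R,3S)-3,7-bis(benzyloxy)-2-[4,5-bis(benzyloxy)-2-bromophenyl]chromane | c1ccccc1COc1ccc2c(c1)O[C@H](c1cc(OCc3ccccc3)c(OCc3ccccc3)cc1Br)[C@@H](OCc1ccccc1)C2 | intermediate
12 | 7-hydroxy-4H-chromen-4-one | O=c1ccoc2cc(O)ccc12 | starting material
13 | 7-(benzyloxy)-4H-chromen-4-one | O=c1ccoc2cc(OCc3ccccc3)ccc12 | intermediate
14 | [3,4-bis(benzyloxy)phenyl]boronic acid | OB(O)c1ccc(OCc2ccccc2)c(OCc2ccccc2)c1 | starting material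
15 | (2S)-7-(benzyloxy)-2-[3,4-bis(benzyloxy)phenyl]chroman-4-one | O=C1C[C@@H](c2ccc(OCc3ccccc3)c(OCc3ccccc3)c2)Oc2cc(OCc3ccccc3)ccc12 | intermediate
16 | aryllithium: 11 with lithium in place of bromine | c1ccccc1COc1ccc2c(c1)O[C@H](c1cc(OCc3ccccc3)c(OCc3ccccc3)cc1[Li])[C@@H](OCc1ccccc1)C2 | intermediate (not isolated)
17 | arylcerium dichloride: 11 with CeCl2 in place of bromine | c1ccccc1COc1ccc2c(c1)O[C@H](c1cc(OCc3ccccc3)c(OCc3ccccc3)cc1[Ce](Cl)Cl)[C@@H](OCc1ccccc1)C2 | intermediate (not isolated)
18 | (2S)-7-(benzyloxy)-4-{4,5-bis(benzyloxy)-2-[(2R,3S)-3,7-bis(benzyloxy)chroman-2-yl]phenyl}-2-[3,4-bis(benzyloxy)phenyl]chroman-4-ol, mixture of C4 epimers | c1ccccc1COc1ccc2c(c1)O[C@H](c1cc(OCc3ccccc3)c(OCc3ccccc3)cc1C1(O)C[C@@H](c3ccc(OCc4ccccc4)c(OCc4ccccc4)c3)Oc3cc(OCc4ccccc4)ccc31)[C@@H](OCc1ccccc1)C2 | intermediate (not isolated)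
19 | (2S)-7-(benzyloxy)-4-{4,5-bis(benzyloxy)-2-[(2R,3S)-3,7-bis(benzyloxy)chroman-2-yl]phenyl}-2-[3,4-bis(benzyloxy)phenyl]-2H-chromene | c1ccccc1COc1ccc2c(c1)O[C@H](c1cc(OCc3ccccc3)c(OCc3ccccc3)cc1C1=C[C@@H](c3ccc(OCc4ccccc4)c(OCc4ccccc4)c3)Oc3cc(OCc4ccccc4)ccc31)[C@@H](OCc1ccccc1)C2 | intermediate
20 | alkylborane: 21 with BH2 in place of the upper 3-OH, same configuration | c1ccccc1COc1ccc2c(c1)O[C@H](c1cc(OCc3ccccc3)c(OCc3ccccc3)cc1[C@@H]1c3ccc(OCc4ccccc4)cc3O[C@H](c3ccc(OCc4ccccc4)c(OCc4ccccc4)c3)[C@H]1B)[C@@H](OCc1ccccc1)C2 | intermediate (not isolated)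
21 | (2R,3S,4R)-7-(benzyloxy)-4-{4,5-bis(benzyloxy)-2-[(2R,3S)-3,7-bis(benzyloxy)chroman-2-yl]phenyl}-2-[3,4-bis(benzyloxy)phenyl]chroman-3-ol | c1ccccc1COc1ccc2c(c1)O[C@H](c1cc(OCc3ccccc3)c(OCc3ccccc3)cc1[C@@H]1c3ccc(OCc4ccccc4)cc3O[C@H](c3ccc(OCc4ccccc4)c(OCc4ccccc4)c3)[C@H]1O)[C@@H](OCc1ccccc1)C2 | intermediate
22 | (2R,3S,4R)-2-(3,4-dihydroxyphenyl)-4-{2-[(2R,3S)-3,7-dihydroxychroman-2-yl]-4,5-dihydroxyphenyl}chroman-3,7-diol | Oc1ccc2c(c1)O[C@H](c1cc(O)c(O)cc1[C@@H]1c3ccc(O)cc3O[C@H](c3ccc(O)c(O)c3)[C@H]1O)[C@@H](O)C2 | target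

**Count and risks**

Total step count: 12. Longest linear sequence: 9 steps (steps 2, 3, 4, 5, 6, 7, 10, 11, 12, from 3-(benzyloxy)phenol).

Steps most likely to fail:

1. Step 5. The titanium reagent may cleave the phenyl ester, or the titanium alkylidene may decay before it engages the hindered 1,1-disubstituted enol ether, so that the sequence stalls at the open-chain stage. The fallback sets out from 6 and separates the two events. Methylenation alone with Cp2TiMe2 (toluene, 65 °C) should give the acyclic enol ether 7, which is isolated on base-washed silica. The ring is then closed without titanium by ruthenium-catalysed ring-closing metathesis with the second-generation Grubbs catalyst (H2IMes)(PCy3)Cl2Ru=CHPh (toluene, 60 °C, 1,4-benzoquinone to suppress alkene migration), which initiates at the allyl terminus and releases ethylene. The route is rejoined at 8. No compound outside the list is made (entry F0).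

2. Step 6. Facial selectivity may be poor because the ring oxygen and the ortho-bromo aryl group depart from the carbocyclic model, and the β-aryloxy borane may undergo β-elimination at the temperature the bulky borane needs. The fallback sets out from 8 and moves the source of absolute configuration from the reagent to an enzyme. Hydroboration-oxidation with BH3·THF (0 °C, then NaOH/H2O2) should give racemic trans-7-(benzyloxy)-2-[4,5-bis(benzyloxy)-2-bromophenyl]chroman-3-ol F1. Kinetic resolution with Pseudomonas cepacia lipase and vinyl acetate (tert-butyl methyl ether, 30 °C) is expected, by the secondary-alcohol rule for lipases, to acetylate the unwanted enantiomer to (2S,3R)-7-(benzyloxy)-2-[4,5-bis(benzyloxy)-2-bromophenyl]chroman-3-yl acetate F2 and leave the (2R,3S) alcohol, which is separated by chromatography. The route is rejoined at 10.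

3. Step 10. The ortho-substituted aryllithium may be quenched by proton transfer from the neighbouring benzylic C2–H. The flavanone may enolise and ring-open (retro-oxa-Michael, with loss of the C2 configuration) in competition with slow 1,2-addition to a hindered ketone. The acid dehydration may also ionise the chromene C2–O bond. The fallback sets out from 15 and avoids both the organometallic reagent and the acid. Condensation with 4-methylbenzenesulfonohydrazide (MeOH, 60 °C) should give N'-[(2S)-7-(benzyloxy)-2-(3,4-bis(benzyloxy)phenyl)chroman-4-ylidene]-4-methylbenzenesulfonohydrazide F3. Palladium-catalysed cross-coupling of F3 with aryl bromide 11 [Pd2(dba)3, XPhos, LiOt-Bu, 1,4-dioxane, 100 °C] proceeds through the diazo compound, a palladium carbene, aryl migration and β-hydride elimination from C3, and should give the 4-aryl-2H-chromene directly. The route is rejoined at 19.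

**Further compounds**

F0 | step 5 | none | none
F1 | step 6 | racemic trans-7-(benzyloxy)-2-[4,5-bis(benzyloxy)-2-bromophenyl]chroman-3-ol (both enantiomers shown) | c1ccccc1COc1ccc2c(c1)O[C@H](c1cc(OCc3ccccc3)c(OCc3ccccc3)cc1Br)[C@@H](O)C2.c1ccccc1COc1ccc2c(c1)O[C@@H](c1cc(OCc3ccccc3)c(OCc3ccccc3)cc1Br)[C@H](O)C2
F2 | step 6 | (2S,3R)-7-(benzyloxy)-2-[4,5-bis(benzyloxy)-2-bromophenyl]chroman-3-yl acetate | c1ccccc1COc1ccc2c(c1)O[C@@H](c1cc(OCc3ccccc3)c(OCc3ccccc3)cc1Br)[C@H](OC(C)=O)C2
F3 | step 10 | N'-[(2S)-7-(benzyloxy)-2-(3,4-bis(benzyloxy)phenyl)chroman-4-ylidene]-4-methylbenzenesulfonohydrazide | Cc1ccc(S(=O)(=O)NN=C2C[C@@H](c3ccc(OCc4ccccc4)c(OCc4ccccc4)c3)Oc3cc(OCc4ccccc4)ccc23)cc1
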